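**Plan**

- Ring numbering used throughout: C1 (quaternary, CH3 and bromovinyl), C2 (CHBr), C3 (CH2), C4 (CHCl), C5 (C(CH3)Cl), C6 (CH2). The target is (1S,2S,4R,5S), with bromovinyl, Br and both Cl on one ring face ("top") and both methyls on the other ("bottom").
- Retrosynthesis cuts C4–Cl and then C5–Cl (back to a C4/C5 epoxide and the C4=C5 alkene), the vinyl C=C (back to a formyl group on C1), the C4–H bond (back to a C4 silyl enol ether), and last the ring bonds C1–C6 and C2–C3.
- Enabling feature: the cis C1/C2 pair (carbon substituent and Br) maps onto a (Z)-β-bromo-α-methyl enal, and C3–C4–C5–C6 onto a 2-silyloxy-3-methylbutadiene whose inner carbons become C4 and C5. The single ring is therefore closed by one [4+2] cycloaddition.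
- Forward: diene (1 step) and (Z)-bromoenal (2 steps) are made separately and joined in the cycloaddition. C4 is then deoxygenated through the enol triflate, the aldehyde is converted into the (E)-bromovinyl group, and the alkene is turned into the cis-dichloride by epoxidation and two invertive chloride substitutions.
- Stereochemistry: the C1/C2 relative configuration comes from the (Z)-alkene geometry and the absolute configuration from a chiral oxazaborolidinium catalyst. C4/C5 come from epoxidation on the bottom face, then inversion at C5 (epoxide opening) and at C4 (deoxychlorination).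

Key step: step 4

Assumption: the (Z)-bromoenal is taken to bind the oxazaborolidinium ion as other 2-substituted acroleins do (formyl C–H···O contact, s-trans enal), so that the (S)-catalyst exposes the enal face leading to the (1S,6S)-cycloadduct; should the bromine reverse this facial sense, the equally accessible (R)-catalyst is the one to use.

**Route**

Step 1
Reactants: 1 3-methylbut-3-en-2-one
Product: 2 tert-butyl(dimethyl)[(3-methylbuta-1,3-dien-2-yl)oxy]silane
Conditions: TBSOTf, Et3N, Et2O, 0 °C
Reagents that add atoms: tert-butyldimethylsilyl trifluoromethanesulfonate, CC(C)(C)[Si](C)(C)OS(=O)(=O)C(F)(F)F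
Why: Soft enolisation and O-silylation of a methyl ketone; the acetyl CH3 carries the only enolisable hydrogens, so the cross-conjugated 2-silyloxydiene is the only enol ether that can form.

Step 2
Reactants: 3 prop-2-yn-1-ol
Product: 5 (Z)-3-bromo-2-methylprop-2-en-1-ol, via magnesiated alkoxide 4 (not isolated)
Conditions: MeMgBr (3 equiv), CuI (10 mol %), THF, −10 °C to rt; then NBS, −30 to 0 °C; aq. NH4Cl
Reagents that add atoms: methylmagnesium bromide, C[Mg]Br; N-bromosuccinimide, O=C1CCC(=O)N1Br
Why: Copper-catalysed, alkoxide-directed anti-carbomagnesiation of the propargylic alcohol delivers CH3 to C2 and magnesium to C3 cis to the CH2O group within a five-membered chelate, and brominolysis of the alkenyl–Mg bond with retention fixes the (Z)-geometry.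

Step 3
Reactants: 5 (Z)-3-bromo-2-methylprop-2-en-1-ol
Product: 6 (Z)-3-bromo-2-methylprop-2-enal
Conditions: activated MnO2 (excess), CH2Cl2, rt, dark; filtered, dried over 4 Å sieves and used as a cold CH2Cl2 solution
Reagents that add atoms: none
Why: Heterogeneous allylic oxidation with MnO2 under neutral conditions, which should leave the (Z)-alkene untouched because no acid, base or nucleophile is present to catalyse isomerisation.

Step 4
Reactants: 2 tert-butyl(dimethyl)[(3-methylbuta-1,3-dien-2-yl)oxy]silane, 6 (Z)-3-bromo-2-methylprop-2-enal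
Product: 7 (1S,6S)-6-bromo-4-[tert-butyl(dimethyl)silyl]oxy-1,3-dimethylcyclohex-3-ene-1-carbaldehyde
Conditions: (S)-3,3-diphenyl-1-(o-tolyl)tetrahydro-1H,3H-pyrrolo[1,2-c][1,3,2]oxazaborole (20 mol %), Tf2NH (20 mol %), CH2Cl2, −78 to −40 °C; Et3N quench
Reagents that add atoms: none
Why: The cationic boron binds the formyl oxygen and lowers the enal LUMO, and the diene CH2 next to the silyloxy carbon (future C3) attacks the bromine-bearing β-carbon (C2) slightly ahead of C6–C1 bonding in a concerted, asynchronous [4+2] cycloaddition. The closest known reaction type is the oxazaborolidinium triflimide-catalysed Diels–Alder reaction of 2-substituted acroleins with 2-silyloxybutadienes. The six-membered carbocycle is closed by this intermolecular suprafacial [4+2] addition, both ring bonds (C1–C6 and C2–C3) forming in one step. C1 and C2 are set together: their cis relationship (Br cis to CHO) is carried over from the (Z)-geometry of 6, and the absolute configuration comes from the catalyst, whose aryl group covers one face of the s-trans enal held by the formyl C–H···O contact, so that the diene adds to the open face and should give the (1S,6S)-adduct. The step needs para regioselectivity, which the silyloxy group secures by outweighing the neighbouring methyl and placing its own carbon at C4; endo/exo selectivity does not arise because both diene termini are unsubstituted. The adduct cannot lose HBr because C1 bears no hydrogen.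

Step 5
Reactants: 7 (1S,6S)-6-bromo-4-[tert-butyl(dimethyl)silyl]oxy-1,3-dimethylcyclohex-3-ene-1-carbaldehyde
Product: 9 (4S,5S)-5-bromo-4-formyl-2,4-dimethylcyclohex-1-en-1-yl trifluoromethanesulfonate, via cesium enolate 8 (not isolated)
Conditions: CsF, PhNTf2, DME, rt
Reagents that add atoms: N-phenylbis(trifluoromethanesulfonimide), O=S(=O)(N(c1ccccc1)S(=O)(=O)C(F)(F)F)C(F)(F)F
Why: Fluoride desilylation releases the regiodefined tetrasubstituted enolate, which is O-triflated in situ before it can equilibrate toward C3 (the isomer that could expel the C2 bromide), while the aldehyde, having no α-hydrogen, is a spectator.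

Step 6
Reactants: 9 (4S,5S)-5-bromo-4-formyl-2,4-dimethylcyclohex-1-en-1-yl trifluoromethanesulfonate
Product: 10 (1S,6S)-6-bromo-1,3-dimethylcyclohex-3-ene-1-carbaldehyde
Conditions: Pd(OAc)2 (5 mol %), PPh3 (10 mol %), HCO2H, Bu3N, DMF, 40 °C
Reagents that add atoms: none
Why: Palladium-catalysed formate reduction of an enol triflate: zerovalent palladium inserts into the vinyl C–O bond far faster than into the hindered secondary C–Br bond, and decarboxylation of the formate complex followed by reductive elimination puts hydrogen on C4 and leaves the C4=C5 alkene in place.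

Step 7
Reactants: 10 (1S,6S)-6-bromo-1,3-dimethylcyclohex-3-ene-1-carbaldehyde
Product: 11 (4S,5S)-4-bromo-5-[(E)-2-bromoethenyl]-1,5-dimethylcyclohex-1-ene
Conditions: CrBr2 (6 equiv), CHBr3 (2 equiv), THF, rt to 50 °C
Reagents that add atoms: bromoform, BrC(Br)Br
Why: Takai olefination: the geminal dichromium species formed from CHBr3 adds to the aldehyde and eliminates to the (E)-bromoalkene, the bromide salt of divalent chromium being chosen so that no chloride can enter the vinyl halide, and C1 has no hydrogen and cannot epimerise.

Step 8
Reactants: 11 (4S,5S)-4-bromo-5-[(E)-2-bromoethenyl]-1,5-dimethylcyclohex-1-ene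
Product: 12 (1R,3S,4S,6S)-4-bromo-3-[(E)-2-bromoethenyl]-1,3-dimethyl-7-oxabicyclo[4.1.0]heptane
Conditions: mCPBA, NaHCO3, CH2Cl2, 0 °C
Reagents that add atoms: 3-chloroperoxybenzoic acid, O=C(OO)c1cccc(Cl)c1
Why: Peracid epoxidation takes the electron-rich trisubstituted C4=C5 alkene and ignores the electron-poor bromovinyl group; in the half-chair with equatorial C2–Br the bromovinyl group is pseudoaxial over the top face, so oxygen should be delivered to the bottom face, which fixes the face from which both chlorides later enter.

Step 9
Reactants: 12 (1R,3S,4S,6S)-4-bromo-3-[(E)-2-bromoethenyl]-1,3-dimethyl-7-oxabicyclo[4.1.0]heptane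
Product: 13 (1S,2S,4S,5S)-5-bromo-4-[(E)-2-bromoethenyl]-2-chloro-2,4-dimethylcyclohexan-1-ol
Conditions: HCl (2 M in Et2O), CH2Cl2, −78 to −30 °C
Reagents that add atoms: hydrogen chloride, Cl
Why: Acid-promoted epoxide opening at the more substituted carbon: chloride attacks tertiary C5 from the top face with inversion in the trans-diaxial mode, which gives the C5 chloride in the target configuration and leaves the C4 hydroxyl on the bottom face.

Step 10
Reactants: 13 (1S,2S,4S,5S)-5-bromo-4-[(E)-2-bromoethenyl]-2-chloro-2,4-dimethylcyclohexan-1-ol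
Product: 15 (1S,2S,4R,5S)-2-bromo-1-[(E)-2-bromoethenyl]-4,5-dichloro-1,5-dimethylcyclohexane, via alkoxyphosphonium chloride 14 (not isolated)
Conditions: PPh3, NCS, CH2Cl2, 0 °C to rt
Reagents that add atoms: N-chlorosuccinimide, O=C1CCC(=O)N1Cl
Why: Appel-type deoxychlorination: the secondary alcohol is activated as its alkoxyphosphonium salt and displaced by chloride in an SN2 step with inversion at C4, which brings the second chlorine onto the top face cis to the C5 chlorine, while the tertiary chloride and both bromides should not react under these neutral conditions.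

**Compound list**

1 | 3-methylbut-3-en-2-one | CC(=O)C(C)=C | starting material
2 | tert-butyl(dimethyl)[(3-methylbuta-1,3-dien-2-yl)oxy]silane | C=C(C)C(=C)O[Si](C)(C)C(C)(C)C | intermediate
3 | prop-2-yn-1-ol | OCC#C | starting material
4 | bromomagnesium (Z)-3-(bromomagnesio)-2-methylprop-2-en-1-olate (magnesiated alkoxide, not isolated) | Br[Mg]OC/C(C)=C\[Mg]Br | intermediate
5 | (Z)-3-bromo-2-methylprop-2-en-1-ol | OC/C(C)=C\Br | intermediate
6 | (Z)-3-bromo-2-methylprop-2-enal | O=C/C(C)=C\Br | intermediate
7 | (1S,6S)-6-bromo-4-[tert-butyl(dimethyl)silyl]oxy-1,3-dimethylcyclohex-3-ene-1-carbaldehyde (Br cis to CHO) | CC1=C(O[Si](C)(C)C(C)(C)C)C[C@H](Br)[C@](C)(C=O)C1 | intermediate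
8 | cesium (4S,5S)-5-bromo-4-formyl-2,4-dimethylcyclohex-1-en-1-olate (cesium enolate, not isolated) | CC1=C([O-])C[C@H](Br)[C@](C)(C=O)C1.[Cs+] | intermediate
9 | (4S,5S)-5-bromo-4-formyl-2,4-dimethylcyclohex-1-en-1-yl trifluoromethanesulfonate | CC1=C(OS(=O)(=O)C(F)(F)F)C[C@H](Br)[C@](C)(C=O)C1 | intermediate
10 | (1S,6S)-6-bromo-1,3-dimethylcyclohex-3-ene-1-carbaldehyde | CC1=CC[C@H](Br)[C@](C)(C=O)C1 | intermediate
11 | (4S,5S)-4-bromo-5-[(E)-2-bromoethenyl]-1,5-dimethylcyclohex-1-ene | CC1=CC[C@H](Br)[C@](C)(/C=C/Br)C1 | intermediate
12 | (1R,3S,4S,6S)-4-bromo-3-[(E)-2-bromoethenyl]-1,3-dimethyl-7-oxabicyclo[4.1.0]heptane (oxygen on the bottom face) | C[C@@]12C[C@@](C)(/C=C/Br)[C@@H](Br)C[C@@H]1O2 | intermediate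
13 | (1S,2S,4S,5S)-5-bromo-4-[(E)-2-bromoethenyl]-2-chloro-2,4-dimethylcyclohexan-1-ol (C5–Cl top, C4–OH bottom) | C[C@]1(Cl)C[C@@](C)(/C=C/Br)[C@@H](Br)C[C@@H]1O | intermediate
14 | [(1S,2S,4S,5S)-5-bromo-4-[(E)-2-bromoethenyl]-2-chloro-2,4-dimethylcyclohexyl]oxy(triphenyl)phosphonium chloride (not isolated) | C[C@]1(Cl)C[C@@](C)(/C=C/Br)[C@@H](Br)C[C@@H]1O[P+](c2ccccc2)(c2ccccc2)c2ccccc2.[Cl-] | intermediate
15 | (1S,2S,4R,5S)-2-bromo-1-[(E)-2-bromoethenyl]-4,5-dichloro-1,5-dimethylcyclohexane | C[C@]1(Cl)C[C@@](C)(/C=C/Br)[C@@H](Br)C[C@H]1Cl | target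

**Step count**

Total steps: 10. Longest linear sequence: 9 steps (from 3 through steps 2 to 10); the diene branch adds step 1.

**Steps most likely to fail, with fallbacks**

Step 4. The trisubstituted β-bromoenal may react slowly, so that Z-to-E isomerisation or a stepwise Mukaiyama–Michael addition with loss of bromide competes. In addition the bromine lies on the formyl-hydrogen edge of the enal, the edge turned toward the catalyst, and may erode facial discrimination. The fallback gives up catalyst control for resolution. It sets out again from 2 and 6, which are combined under achiral Me2AlCl (CH2Cl2, −78 °C) to give 7 together with its mirror image, the (1R,6R)-aldehyde F1. Condensation of the mixture with (1S,2S)-N,N′-dimethyl-1,2-diphenylethane-1,2-diamine (4 Å molecular sieves, CH2Cl2) should give two diastereomeric aminals, the imidazolidine F2 from 7 and the imidazolidine F3 from F1, which are separated by chromatography. Hydrolysis of F2 on wet silica gel or with cold aqueous acetic acid in THF returns enantiopure 7, where the route is rejoined.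

Step 8. A peracid is a small reagent and both half-chairs of 11 are populated, so facial selectivity may be poor and oxygen may also be delivered to the top face. The fallback replaces direct epoxidation by dihydroxylation and ring closure with overall retention. It sets out from 11: the bulkier oxidant (K2OsO4·2H2O cat., NMO, acetone–water) should discriminate the faces better and give the bottom-face cis-diol F4. MeC(OMe)3 with PPTS converts this into the cyclic orthoacetate F5, and Me3SiCl opens the derived acetoxonium ion with chloride and inversion to the trans chloro acetate F6. K2CO3 in MeOH then removes the acetate and closes the ring with a second inversion; either regiochemistry of chloride attack converges on epoxide 12, where the route is rejoined.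

Step 10. C4 sits next to the fully substituted C5, and the C5 chlorine is antiperiplanar to the leaving group, so E2 loss toward C3 or chlorine participation (retention or a 1,2-shift) may outrun invertive displacement. The fallback changes both the precursor and the leaving group. It sets out from 11 and bypasses 12 to 14: PhSeCl adds anti across C4=C5 (CH2Cl2, −78 °C to rt, with equilibration to the adduct carrying chloride on tertiary C5), and reversible seleniranium formation with trans-diaxial opening should favour the β-chloro selenide F7 with selenium on the bottom face. SO2Cl2 oxidises it to the tetravalent selenium dichloride F8, whose much better leaving group is displaced by chloride (Bu4NCl) with inversion at C4, which comes back to the route directly at target 15.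

**Further compounds**

F1 | step 4 | (1R,6R)-6-bromo-4-[tert-butyl(dimethyl)silyl]oxy-1,3-dimethylcyclohex-3-ene-1-carbaldehyde | CC1=C(O[Si](C)(C)C(C)(C)C)C[C@@H](Br)[C@@](C)(C=O)C1
F2 | step 4 | (4S,5S)-2-[(1S,6S)-6-bromo-4-[tert-butyl(dimethyl)silyl]oxy-1,3-dimethylcyclohex-3-en-1-yl]-1,3-dimethyl-4,5-diphenylimidazolidine | CC1=C(O[Si](C)(C)C(C)(C)C)C[C@H](Br)[C@](C)(C3N(C)[C@@H](c4ccccc4)[C@H](c4ccccc4)N3C)C1
F3 | step 4 | (4S,5S)-2-[(1R,6R)-6-bromo-4-[tert-butyl(dimethyl)silyl]oxy-1,3-dimethylcyclohex-3-en-1-yl]-1,3-dimethyl-4,5-diphenylimidazolidine | CC1=C(O[Si](C)(C)C(C)(C)C)C[C@@H](Br)[C@@](C)(C3N(C)[C@@H](c4ccccc4)[C@H](c4ccccc4)N3C)C1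
F4 | step 8 | (1R,2S,4S,5S)-4-bromo-5-[(E)-2-bromoethenyl]-1,5-dimethylcyclohexane-1,2-diol | C[C@@]1(O)C[C@@](C)(/C=C/Br)[C@@H](Br)C[C@@H]1O
F5 | step 8 | cyclic orthoacetate of F4 (2-methoxy-2-methyl-1,3-dioxolane fused at C4/C5, orthoester carbon undefined) | C[C@@]12C[C@@](C)(/C=C/Br)[C@@H](Br)C[C@@H]1OC(C)(OC)O2
F6 | step 8 | (1S,2S,4S,5S)-5-bromo-4-[(E)-2-bromoethenyl]-2-chloro-2,4-dimethylcyclohexyl acetate | C[C@]1(Cl)C[C@@](C)(/C=C/Br)[C@@H](Br)C[C@@H]1OC(C)=O
F7 | step 10 | [(1S,2S,4S,5S)-5-bromo-4-[(E)-2-bromoethenyl]-2-chloro-2,4-dimethylcyclohexyl] phenyl selenide | C[C@]1(Cl)C[C@@](C)(/C=C/Br)[C@@H](Br)C[C@@H]1[Se]c2ccccc2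
F8 | step 10 | [(1S,2S,4S,5S)-5-bromo-4-[(E)-2-bromoethenyl]-2-chloro-2,4-dimethylcyclohexyl](dichloro)phenylselenium | C[C@]1(Cl)C[C@@](C)(/C=C/Br)[C@@H](Br)C[C@@H]1[Se](Cl)(Cl)c2ccccc2
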